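Per millimolar of X, the plateaus of the two earlier runs at 16 °C give a steady ratio of G to E. The rate of G over the rate of E reads a·X, where a is a selectivity factor for one temperature and X is what stands in the flask at that moment.

| flask | J | X | temperature | remark | time |
|---|---|---|---|---|---|
| Sunday's | 0.0050 M (fed, over 20 min) | 10 mM | 16 °C | run made earlier |  |
| Wednesday's | 0.0075 M (fed, over 20 min) | 10 mM | 30 °C | run made earlier |  |
| Friday's | 0.010 M (fed, over 20 min) | 20 mM | 16 °C | run made earlier |  |
| green | 0.010 M (fed, over 30 min) | 10.0 mM |  | at 10 °C throughout | 6.0 h |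
| blue | 0.010 M (fed, over 20 min) | 10.0 mM |  | at 10 °C until 20 min, from then on at 35 °C | 2.0 h |

| run | time / min | G / % | J / % |
|---|---|---|---|
| Sunday's | 6.00 | 15.2 | 1.1 |
| Sunday's | 20.0 | 46.1 | 2.7 |
| Sunday's | 30.0 | 47.2 | 0 |
| Sunday's | 50.0 | 47.3 | 0 |
| Sunday's | 80.0 | 47.3 | 0.4 |
| Sunday's | 90.0 | 47.1 | 0.6 |
| Wednesday's | 3.00 | 3.9 | 0.3 |
| Wednesday's | 4.00 | 5.8 | 0.4 |
| Wednesday's | 8.00 | 9.7 | 0 |
| Wednesday's | 15.0 | 18.0 | 0.5 |
| Wednesday's | 20.0 | 21.6 | 0.9 |
| Wednesday's | 30.0 | 21.0 | 0.1 |
| Friday's | 8.00 | 27.1 | 1.3 |
| Friday's | 25.0 | 63.8 | 0.3 |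
| Friday's | 40.0 | 63.8 | 0 |
| Friday's | 60.0 | 64.3 | 0.6 |
| Friday's | 90.0 | 63.4 | 0 |

(readings scatter by 0.5 percentage points)

1. the flask that ends with the higher amount of G, in percent of the J charged, or "neither" when 2 percentage points or less lies between them (green / blue / neither)
2. final G, as a percentage of the J charged, in green
3. final G, as a percentage of the J charged, in blue

- candidate steps: J + X -> G; J + X -> E; J <-> L
- percentages count the whole charge, also what has not yet gone in

J reads 2.7% at the end of Sunday's feed, so X falls in step with the dosing. Taking E as the rest of the charge and X̄ as the mean X during that fall, a = G/(E·X̄). Sunday gives 0.120 mM⁻¹ and Friday, with other charges at the same temperature, gives 0.117 mM⁻¹, so the rule holds. Wednesday, at 30 °C, reads 0.0425 mM⁻¹. A straight line in ln a against temperature carries this to 10 °C: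

a = 0.186 mM⁻¹, u = a·X₀ = 1.86

Here X₀ is the charge of X, which in green equals the charge of J. The share of G at any moment is aX/(aX + 1), and this curve bends downward as X falls. Its mean over the fall from X₀ to zero therefore lies below the value at half the charge and above the chord:

upper bound: 48.2%
lower bound: 32.5%

Integrating the share in closed form closes the bracket:

Φ = 1 − ln(1 + u)/u = 43.6%

This Φ is the share of a used-up charge of X that ends as G. The reckoning gives green and blue the same Φ, since blue's feed also runs at 10 °C. Heating lowers a, but it reaches only the J left at the change, so this reckoning expects the two flasks to end within 2 percentage points.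

The forecast says neither, with 44.5% for green (40% to 49%) and 43% for blue (37% to 47%): “Feed time hardly matters.” Its green value stands inside the bracket and a little above this Φ.

The flasks give neither: green ends at 44.7% and blue at 44.2%.

    J + X → G (k = 110 L mol⁻¹ min⁻¹, Ea = 36.0 kJ mol⁻¹)
    J + X → E, rate k2*[J] as long as [X] is above zero (k = 0.560 min⁻¹, Ea = 89.0 kJ mol⁻¹)
    J ⇌ L (K = 17.0, k = 0.0110 min⁻¹, Ea = 82.0 kJ mol⁻¹, ΔH = 53.0 kJ mol⁻¹)
    (constants at 10 °C)

Green, with X at 0.860% of its charge at 6.00 h, stands 1.1 points above Φ. Blue holds G 44.1% at the change of temperature, while its E goes from 48.0% to 54.9%. The neighbour of green charged with 0.017 M of J has 0.588 equiv of X, so X is the limiting reagent and G should be Φ·X₀ over the J charged, 25.6%. That flask gives 26.3%, with 0% of X left. At 6.00 h it holds 38.1% as L and 3.05% as J.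

All runs are calculated with made-up constants, and the scatter is random.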